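**Two plateaus.** The south run got half the partner of the south-west flask, and at its last reading it held more starting material, 59.8 % against 42.8 %. Product stood still in both.

| flask | starting material | partner | initiator | remark | time |
|---|---|---|---|---|---|
| south-west | 0.30 M | 1.5 equiv | 1.5 mol% | the very flask that is asked about, followed so far |  |
| south | 0.30 M | 0.75 equiv | 1.5 mol% | run made earlier |  |
| flask | 0.30 M | 1.50 equiv | 1.5 mol% |  | 12 h |

- south-west (time / min: product / %, starting material / %): 40.0: 53.8, 44.5; 120: 54.9, 45.0; 180: 53.9, 43.8; 300: 53.6, 43.2; 480: 53.6, 42.8
- south (time / min: product / %, starting material / %): 12.0: 39.1, 59.9; 25.0: 38.8, 61.0; 30.0: 39.2, 60.9; 50.0: 38.8, 60.1; 60.0: 39.0, 59.8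

(readings scatter by 0.5 percentage points)

- Thursday's: at 12 h add partner, 100 % of the amount charged, then wait 12 h
- Tuesday's: change nothing and wait 12 h more
- Monday's: at 12 h take out 90 % of the product then present, then wait 12 h
- Sunday's: at 12 h add starting material, 50.0 % of the amount charged, then wait 12 h

- product taken out counts as made
- the numbers in the tables scatter with a standard deviation of 0.5 percentage points
- additions bring no volume worth counting

1. product, in percent of the starting material first charged, at 12 h
2. the option that brings most further product ("none" if no option brings more than 2 percentage points) (Thursday's / Tuesday's / Monday's / Sunday's / none)
3. product present, with what was taken out counted in, in percent of the starting material first charged, after Thursday's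
4. product present, with what was taken out counted in, in percent of the starting material first charged, after Sunday's

**What matters.** Time matters little. Product in the south-west flask moved 0.2 percentage points between 40.0 min and 480 min, less than the scatter of 0.5 points. That scatter is also far below the gap of 17 points in starting material between the runs, so single readings can be off without harm. Partner matters: going from 0.75 equiv to 1.5 equiv raised product by 15 points. Initiator stood at 1.5 mol% in both runs, so the runs say nothing about it. That is our weak point.

**The ratio.** We divide the fractional loss rate of starting material by the fractional loss rate of partner, so time drops out. This exchange ratio is a number read from the runs, and it is what must be known well. We suppose it stays steady and that partner stops acting at the same low level in both runs. Starting material left then goes as partner charged, raised to minus the ratio. The last readings give 0.483.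

**Our reckoning.** The mean of the readings puts product at 54.0 %. We take the plateau to mark the end of free partner, so Tuesday's, Monday's and Sunday's should bring nothing, and Sunday's stays at that figure. Thursday's should gain 12 points. With half the ratio, the gain would be 6.6 points.

The forecast, reasoning “so equilibrium re-forms”, gave 53 % at 12 h, Monday's as best, 65 % after Thursday's and 64.5 % after Sunday's, and so parts from us on the best option and on Sunday's.

**The result.** The flask gives 54.1 % at 12 h, with Thursday's best at 65.9 %, and 54.1 % after Sunday's.

    partner → decomposed reagent (k = 0.240 min⁻¹)
    initiator → 2 initiating radical (k = 0.00560 min⁻¹)
    partner + first chain carrier → product + second chain carrier (k = 1.20 × 10⁵ L mol⁻¹ min⁻¹)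
    starting material + initiating radical → capped initiator + first chain carrier (k = 5.50 × 10⁵ L mol⁻¹ s⁻¹)
    2 second chain carrier → ended chains (k = 2.60 × 10⁶ L mol⁻¹ s⁻¹)
    starting material + second chain carrier → by-product + first chain carrier (k = 2.40 × 10⁵ L mol⁻¹ min⁻¹)

**Afterwards.** Thursday's gained 12 points against our 12 points. For the neighbour flask with 6.00 equiv of partner, the ratio gives 21.9 % of starting material left, and that flask holds 19 %. At 1.72 min in the flask, partner turned into decomposed reagent 2.6 times as fast as it turned into product. That step's half-life of 2.9 min is far shorter than the 120 min of initiator, and at 720 min free partner stood at 0 % with 43 % of the starting material still there.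

The numbers in the tables are simulated for substances that don't exist.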